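**Retrosynthetic overview**
1. Target ⇐ Sharpless epoxidation (13R,14R) of the 13E-allylic alcohol ⇐ Negishi carboalumination/hydroxymethylation of a terminal alkyne (side chain finished last).
2. 1(10)-Alkene and C18 methyl ester ⇐ syn (Burgess) dehydration of a 10β-hydroxy ester ⇐ γ-lactone ⇐ oxidation of a 10β,18-ether.
3. Both rings and C5, C8, C9, C10 ⇐ one cationic cascade of an acyclic (S)-epoxide: ring A (C4–C5), then ring B (C9–C10), 1,2-H (C9→C8), 1,2-Me (C10→C9), capture at C10 by the oxygen freed in the first step.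
4. Epoxide ⇐ terminal SeO2 oxidation, Sharpless epoxidation, hydride opening and ring closure on a farnesyl-derived trienyne.
5. Trienyne ⇐ (E,E)-farnesyl bromide + lithiated 1-(trimethylsilyl)propyne.

Assumption: the SMILES is read literally, so H-5 is on the same face as the methyl groups on C8 and C9 (5R); the route is designed for that isomer.

Naming convention for the cyclic compounds: target skeleton numbering ("halimane"). C1–C10 are the decalin (ring fusion C5/C10), C11–C16 the side chain on C9 (Me-16 on C13), Me-17 is on C8, C18 is the oxygenated carbon on C4, Me-19 is on C4, and Me-20 is on C9 (on C10 before it migrates). α is the face of H-5 in the target. Unless a name says otherwise, C18 and the side chain are β and Me-17, Me-19, Me-20 are α.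

**Step 1**
Reactants: 1 (2E,6E)-farnesyl bromide; 2 trimethyl(prop-1-yn-1-yl)silane
Product: 4 trimethyl[(5E,9E)-6,10,14-trimethylpentadeca-5,9,13-trien-1-yn-1-yl]silane, via propargyllithium 3 (not isolated)
Conditions: 2, n-BuLi, THF, −78 → −20 °C; then 1, −78 → 0 °C
Reagents that add atoms: none
Why: SN2 alkylation of the primary allylic bromide by the silyl-stabilised propargylic lithium reagent (Corey–Kirst 1,5-enyne synthesis) leaves the E,E geometry of the farnesyl unit untouched.

**Step 2**
Reactants: 4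
Product: 5 (2E,6E,10E)-2,6,10-trimethyl-15-(trimethylsilyl)pentadeca-2,6,10-trien-14-yn-1-ol
Conditions: SeO2 (0.5 equiv), t-BuOOH (2 equiv), salicylic acid (0.1 equiv), CH2Cl2, 0 °C → rt, stopped at partial conversion and recycled
Reagents that add atoms: selenium dioxide, O=[Se]=O; tert-butyl hydroperoxide, CC(C)(C)OO
Why: selenium dioxide allylic oxidation (ene reaction then [2,3]-sigmatropic shift) hydroxylates the E-methyl of the terminal isopropylidene group, the most reactive alkene of a polyprenyl chain, giving the 2E-allylic alcohol.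

**Step 3**
Reactants: 5
Product: 6 [(2R,3R)-3-[(3E,7E)-3,7-dimethyl-12-(trimethylsilyl)dodeca-3,7-dien-11-yn-1-yl]-2-methyloxiran-2-yl]methanol
Conditions: Ti(OiPr)4 (10 mol %), D-(−)-diethyl tartrate (12 mol %), t-BuOOH, 4 Å MS, CH2Cl2, −20 °C
Reagents that add atoms: tert-butyl hydroperoxide, CC(C)(C)OO
Why: Katsuki–Sharpless asymmetric epoxidation with D-(−)-tartrate gives the (2R,3R)-epoxy alcohol, which fixes the quaternary centre that becomes C4, while the isolated alkenes and the alkyne do not react.

**Step 4**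
Reactants: 6
Product: 7 (2S,6E,10E)-2,6,10-trimethyl-15-(trimethylsilyl)pentadeca-6,10-dien-14-yne-1,2-diol
Conditions: LiAlH4, THF, 0 °C → rt
Reagents that add atoms: none
Why: SN2 hydride opening at the less substituted epoxide carbon gives the 1,2-diol and leaves the C–O bond at the quaternary carbon, and so its configuration, intact.

**Step 5**
Reactants: 7
Product: 10 (2S)-2-[(4E,8E)-4,8-dimethyltrideca-4,8-dien-12-yn-1-yl]-2-methyloxirane, via monotosylate 8 (not isolated), via silyl epoxide 9 (not isolated)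
Conditions: TsCl, Et3N, DMAP (cat.), CH2Cl2, 0 °C; then K2CO3, MeOH, rt
Reagents that add atoms: none
Why: selective sulfonylation of the primary alcohol and intramolecular Williamson closure by the tertiary alkoxide form the 2,2-disubstituted epoxide without touching the stereocentre, and K2CO3/MeOH also cleaves the alkynyl C–Si bond.

**Step 6**
Reactants: 10
Product: 15 10β,18-epoxy-15,16-dinor-5αH-halim-13-yne, via 8-yl cation 11 (not isolated), via 9-yl cation 12 (not isolated), via 10-yl cation 13 (not isolated), via 5(10)-ene alcohol 14 (not isolated)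
Conditions: BF3·OEt2 (0.5 equiv), CH2Cl2 (0.01 M), −78 °C, then → rt until the ether ratio is constant; Et3N, aq. NaHCO3
Reagents that add atoms: none
Why: Proposed new method: BF3 opens the epoxide at tertiary C4 with inversion while the C5=C10 alkene attacks anti and the C8=C9 alkene closes ring B (Lewis-acid epoxy-polyene bicyclisation through a chair/chair fold with the CH2O–BF3 arm equatorial and Me-19 axial, giving the trans-fused 8-yl cation with Me-20 α and H-5, H-9 β); H-9 then shifts to C8 and Me-20 to C9, each suprafacially (the biosynthetic halimane rearrangement, known for BF3-treated labdane and drimane 8-cations), the C10 cation drains to the 5(10)-alkene, and acid-mediated trans-diaxial addition of the 1,3-disposed 18-OH across it (O to C10 on the β face, H to C5 on the α face) gives the all-chair trans-fused ether, the thermodynamic sink because its 5β-H epimer would force Me-17 and C1 into a 1,3-diaxial clash; closest known reaction types are epoxide-initiated cation–olefin cyclisation and acid-induced 1,2-H/1,2-Me shift followed by cycloetherification of the rearranged alkene.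

**Step 7**
Reactants: 15
Product: 16 15,16-dinor-5αH-halim-13-yn-18,10β-olide
Conditions: CrO3, AcOH/H2O, rt
Reagents that add atoms: chromium trioxide, O=[Cr](=O)=O
Why: chromic acid oxidation of a cyclic ether to the lactone can only occur at C18 (C10 is fully substituted), as in the oxidation of ambroxide-type tetrahydrofurans to γ-lactones, and a terminal alkyne tolerates chromic acid.

**Step 8**
Reactants: 16
Product: 18 methyl 10β-hydroxy-15,16-dinor-5αH-halim-13-yn-18-oate, via potassium carboxylate 17 (not isolated)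
Conditions: KOH, MeOH/H2O, 70 °C; evaporate; MeI, DMF, 0 °C → rt
Reagents that add atoms: potassium hydroxide, [K+].[OH-]; iodomethane, CI
Why: saponification by acyl–oxygen cleavage keeps the C10–O bond and its β configuration, and SN2 methylation of the carboxylate gives the hydroxy ester without any acid that would re-close the lactone.

**Step 9**
Reactants: 18
Product: 20 methyl (4S,5R,8R,9S)-15,16-dinorhalim-1(10)-en-13-yn-18-oate, via sulfamate ester 19 (not isolated)
Conditions: MeO2CN(−)SO2N(+)Et3 (Burgess reagent), PhMe, rt → 50 °C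
Reagents that add atoms: none
Why: Burgess dehydration is a syn (Ei) elimination through the sulfamate ester, and the 10β leaving group has a syn β-hydrogen only at C1 (H-5 is α, C9 is quaternary), so only the 1(10)-alkene forms and the C5 centre is kept.

**Step 10**
Reactants: 20
Product: 23 methyl (4S,5R,8R,9S,13E)-15-hydroxyhalima-1(10),13-dien-18-oate, via alkenylalane 21 (not isolated), via lithium alanate 22 (not isolated)
Conditions: Me3Al, Cp2ZrCl2 (25 mol %), CH2Cl2, 0 °C → rt; evaporate; n-BuLi, THF/hexane, −78 °C; (CH2O)n, −78 °C → rt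
Reagents that add atoms: trimethylaluminium, C[Al](C)C; formaldehyde as paraformaldehyde, C=O
Why: Negishi zirconium-catalysed carboalumination adds Me and Al syn across the terminal alkyne with Me on the internal carbon, and the derived alanate is hydroxymethylated with retention, giving the 13E-trisubstituted allylic alcohol.

**Step 11**
Reactants: 23
Product: 24 methyl (4S,5R,8R,9S,13R,14R)-13,14-epoxy-15-hydroxyhalim-1(10)-en-18-oate
Conditions: Ti(OiPr)4, D-(−)-diethyl tartrate, t-BuOOH, 4 Å MS, CH2Cl2, −20 °C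
Reagents that add atoms: tert-butyl hydroperoxide, CC(C)(C)OO
Why: Katsuki–Sharpless asymmetric epoxidation with D-(−)-tartrate sets C13 and C14 as R,R under reagent control, and the 1(10)-alkene, which has no allylic hydroxyl, is left alone.

**Compound list**
1 | (2E,6E)-1-bromo-3,7,11-trimethyldodeca-2,6,10-triene ((E,E)-farnesyl bromide) | CC(C)=CCC/C(C)=C/CC/C(C)=C/CBr | starting material
2 | trimethyl(prop-1-yn-1-yl)silane | CC#C[Si](C)(C)C | starting material
3 | [3-(trimethylsilyl)prop-2-yn-1-yl]lithium | [Li]CC#C[Si](C)(C)C | intermediate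
4 | trimethyl[(5E,9E)-6,10,14-trimethylpentadeca-5,9,13-trien-1-yn-1-yl]silane | C[Si](C)(C)C#CCC/C=C(C)/CC/C=C(C)/CCC=C(C)C | intermediate
5 | (2E,6E,10E)-2,6,10-trimethyl-15-(trimethylsilyl)pentadeca-2,6,10-trien-14-yn-1-ol | C[Si](C)(C)C#CCC/C=C(C)/CC/C=C(C)/CC/C=C(C)/CO | intermediate
6 | [(2R,3R)-3-[(3E,7E)-3,7-dimethyl-12-(trimethylsilyl)dodeca-3,7-dien-11-yn-1-yl]-2-methyloxiran-2-yl]methanol | C[Si](C)(C)C#CCC/C=C(C)/CC/C=C(C)/CC[C@H]1O[C@]1(C)CO | intermediate
7 | (2S,6E,10E)-2,6,10-trimethyl-15-(trimethylsilyl)pentadeca-6,10-dien-14-yne-1,2-diol | C[Si](C)(C)C#CCC/C=C(C)/CC/C=C(C)/CCC[C@](C)(O)CO | intermediate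
8 | (2S,6E,10E)-2-hydroxy-2,6,10-trimethyl-15-(trimethylsilyl)pentadeca-6,10-dien-14-yn-1-yl 4-methylbenzenesulfonate | C[Si](C)(C)C#CCC/C=C(C)/CC/C=C(C)/CCC[C@](C)(O)COS(=O)(=O)c1ccc(C)cc1 | intermediate
9 | trimethyl[(5E,9E)-6,10-dimethyl-13-[(2S)-2-methyloxiran-2-yl]trideca-5,9-dien-1-yn-1-yl]silane | C[Si](C)(C)C#CCC/C=C(C)/CC/C=C(C)/CCC[C@@]1(C)CO1 | intermediate
10 | (2S)-2-[(4E,8E)-4,8-dimethyltrideca-4,8-dien-12-yn-1-yl]-2-methyloxirane | C#CCC/C=C(C)/CC/C=C(C)/CCC[C@@]1(C)CO1 | intermediate
11 | 8-yl cation (trans-fused, 18-O–BF3 zwitterion; Me-20 α on C10, H-5 β, H-9 β, side chain α) | F[B-](F)(F)OC[C@@]1(C)CCC[C@]2(C)[C@@H]1CC[C+](C)[C@H]2CCC#C | intermediate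
12 | 9-yl cation (H-8 β, Me-17 α; Me-20 α still on C10; H-5 β) | F[B-](F)(F)OC[C@@]1(C)CCC[C@]2(C)[C@@H]1CC[C@@H](C)[C+]2CCC#C | intermediate
13 | 10-yl cation (Me-20 α on C9, side chain β, H-5 β) | F[B-](F)(F)OC[C@@]1(C)CCC[C+]2[C@@H]1CC[C@@H](C)[C@]2(C)CCC#C | intermediate
14 | 15,16-dinorhalim-5(10)-en-13-yn-18-ol (as its BF3 complex) | OC[C@@]1(C)CCCC2=C1CC[C@@H](C)[C@]2(C)CCC#C | intermediate
15 | 10β,18-epoxy-15,16-dinor-5αH-halim-13-yne | O1C[C@@]2(C)CCC[C@]13[C@H]2CC[C@@H](C)[C@]3(C)CCC#C | intermediate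
16 | 15,16-dinor-5αH-halim-13-yn-18,10β-olide | O1C(=O)[C@@]2(C)CCC[C@]13[C@H]2CC[C@@H](C)[C@]3(C)CCC#C | intermediate
17 | potassium 10β-hydroxy-15,16-dinor-5αH-halim-13-yn-18-oate | [K+].[O-]C(=O)[C@@]1(C)CCC[C@@]2(O)[C@H]1CC[C@@H](C)[C@]2(C)CCC#C | intermediate
18 | methyl 10β-hydroxy-15,16-dinor-5αH-halim-13-yn-18-oate | COC(=O)[C@@]1(C)CCC[C@@]2(O)[C@H]1CC[C@@H](C)[C@]2(C)CCC#C | intermediate
19 | triethylammonium salt of the 10β-O-[N-(methoxycarbonyl)sulfamate] of 18 | COC(=O)[C@@]1(C)CCC[C@@]2(OS(=O)(=O)[N-]C(=O)OC)[C@H]1CC[C@@H](C)[C@]2(C)CCC#C.CC[NH+](CC)CC | intermediate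
20 | methyl (4S,5R,8R,9S)-15,16-dinorhalim-1(10)-en-13-yn-18-oate | COC(=O)[C@@]1(C)CCC=C2[C@H]1CC[C@@H](C)[C@]2(C)CCC#C | intermediate
21 | methyl (13E)-14-(dimethylalumanyl)-15-norhalima-1(10),13-dien-18-oate | COC(=O)[C@@]1(C)CCC=C2[C@H]1CC[C@@H](C)[C@]2(C)CC/C(C)=C/[Al](C)C | intermediate
22 | lithium butyl(dimethyl)alanate of 21 | [Li+].COC(=O)[C@@]1(C)CCC=C2[C@H]1CC[C@@H](C)[C@]2(C)CC/C(C)=C/[Al-](C)(C)CCCC | intermediate
23 | methyl (4S,5R,8R,9S,13E)-15-hydroxyhalima-1(10),13-dien-18-oate | COC(=O)[C@@]1(C)CCC=C2[C@H]1CC[C@@H](C)[C@]2(C)CC/C(C)=C/CO | intermediate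
24 | methyl (4S,5R,8R,9S,13R,14R)-13,14-epoxy-15-hydroxyhalim-1(10)-en-18-oate (CNP0324371.2) | COC(=O)[C@@]1(C)CCC=C2[C@H]1CC[C@@H](C)[C@]2(C)CC[C@@]1(C)O[C@@H]1CO | target

**Totals**
Total steps: 11. Longest linear sequence: 11 (from 1).

**Steps most likely to fail**

Step 6 (cascade). Three things can go wrong:
- The exocyclic epoxide controls C4 by inversion, but the ring-A fold (CH2O arm equatorial versus axial) is decided only by sterics, and it sets the sense of all ring centres relative to C4.
- A 2,2-disubstituted epoxide can instead undergo hydride shift to the aldehyde.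
- Equilibration to the trans-fused ether may be incomplete.

Fallback, setting out from 10 and coming back at 16: cyclise 10 with MeAlCl2 (CH2Cl2, −78 °C), a Lewis acid that also scavenges protons, so the reaction stops at the kinetic bicyclic alkene, the trans-fused 8(17)-ene primary alcohol F1. Oxidise it with Dess–Martin periodinane to the aldehyde F2 and with NaClO2/NaH2PO4/2-methyl-2-butene to the carboxylic acid F3. Then treat F3 with TfOH (CH2Cl2, −40 → 0 °C): protonation of the exocyclic alkene regenerates the 8-yl cation, the same two shifts follow, and the 4β-CO2H, which is 1,3 to C10, adds across the 5(10)-alkene to close lactone 16 directly. The diastereomers are separated at the crystalline acid stage, and the ether oxidation is no longer needed.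

Step 7 (ether to lactone). Chromic acid may attack the alkyne or the tertiary C–H bonds faster than the hindered neopentyl OCH2.

Fallback, setting out from 15 and coming back at 20: open the ether by a syn β-elimination with Et2Al–N(2,2,6,6-tetramethylpiperidide) (PhMe, 0 → 60 °C). Aluminium binds the ether oxygen and the amide removes the only syn β-hydrogen, H-1β, giving the 1(10)-ene primary alcohol F4. Dess–Martin oxidation gives the aldehyde F5, NaClO2 oxidation the acid F6, and Me3SiCHN2 in MeOH/PhMe the ester 20.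

Step 9 (Burgess dehydration). The hydroxy ester 18 has OH and CO2Me 1,3-diaxial and may re-close to lactone 16 faster than the hindered tertiary alcohol is sulfamoylated.

Fallback, setting out from 16 and coming back at 20: reduce the lactone with LiAlH4 to the 10β,18-diol F7, which cannot re-close under neutral conditions. Silylate its primary alcohol (t-BuMe2SiCl, imidazole) to the silyl ether F8. Run the same Burgess syn-elimination on F8 to give the 1(10)-ene silyl ether F9. Remove the silyl group with Bu4NF to reach alcohol F4, which is oxidised and esterified through F5 and F6 as above to return at 20.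

**Further compounds**
F1 | step 6 | 15,16-dinor-5βH-labd-8(17)-en-13-yn-18-ol of the series with Me-20 α on C10, H-9 β and the side chain α on C9 | OC[C@@]1(C)CCC[C@]2(C)[C@@H]1CCC(=C)[C@H]2CCC#C
F2 | step 6 | the corresponding 18-al | O=C[C@@]1(C)CCC[C@]2(C)[C@@H]1CCC(=C)[C@H]2CCC#C
F3 | step 6 | the corresponding 18-oic acid | OC(=O)[C@@]1(C)CCC[C@]2(C)[C@@H]1CCC(=C)[C@H]2CCC#C
F4 | step 7 | (4S,5R,8R,9S)-15,16-dinorhalim-1(10)-en-13-yn-18-ol | OC[C@@]1(C)CCC=C2[C@H]1CC[C@@H](C)[C@]2(C)CCC#C
F5 | step 7 | (4S,5R,8R,9S)-15,16-dinorhalim-1(10)-en-13-yn-18-al | O=C[C@@]1(C)CCC=C2[C@H]1CC[C@@H](C)[C@]2(C)CCC#C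
F6 | step 7 | (4S,5R,8R,9S)-15,16-dinorhalim-1(10)-en-13-yn-18-oic acid | OC(=O)[C@@]1(C)CCC=C2[C@H]1CC[C@@H](C)[C@]2(C)CCC#C
F7 | step 9 | 15,16-dinor-5αH-halim-13-yne-10β,18-diol | OC[C@@]1(C)CCC[C@@]2(O)[C@H]1CC[C@@H](C)[C@]2(C)CCC#C
F8 | step 9 | 18-(tert-butyldimethylsilyloxy)-15,16-dinor-5αH-halim-13-yn-10β-ol | CC(C)(C)[Si](C)(C)OC[C@@]1(C)CCC[C@@]2(O)[C@H]1CC[C@@H](C)[C@]2(C)CCC#C
F9 | step 9 | tert-butyldimethylsilyl ether of F4 | CC(C)(C)[Si](C)(C)OC[C@@]1(C)CCC=C2[C@H]1CC[C@@H](C)[C@]2(C)CCC#C
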